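## The problem

Compound 13 is the (E)-4-hydroxycinnamate of a guai-1(10)-ene-8,11-diol. Guaiane numbering is used throughout: ring A is the cyclopentane C1–C5, ring B the seven-membered ring C1, C5–C10, C15 is the methyl on C4, C14 the methyl on C10, C11 the carbinol carbon on C7, and the ester oxygen sits on C8.

The two rings share the C1–C5 bond, and C1 is also one end of the tetrasubstituted C1=C10 alkene. The alkene therefore has to be placed at one defined position beside the ring fusion and held there while C8 passes through the ketone level, where it is β,γ to the carbonyl and one proton shift from conjugation. Four stereocentres are present, 4S and 5S in ring A, 7S and 8S in ring B. H4, H5 and H7 lie on one face and H8 on the other, so C15 is cis to C6 and the C8 oxygen is trans to the C7 side chain.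

Only C5 can arise in a skeleton-forming event, and it must then relay. It distinguishes the two faces of C4, and it sets the ring B conformation in which the C7 side chain is pseudo-equatorial. The C11 hydroxyl on C7 can in turn deliver hydride to C8. The C15 methyl cis to C6 is the less stable arrangement on a cyclopentane, so C4 has to be set under kinetic control.

The groups that will not survive rough treatment are:
- the tertiary C11 carbinol (dehydration, and retro-aldol loss of acetone while C8 is a ketone);
- the C1=C10 alkene (migration under acid or base);
- the hydroxycinnamate (base-labile ester, free phenol, isomerisable alkene), which should therefore come last.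

The feature that opens the route is the C1–C5 fusion bond flanked by C1=C10, with oxygen on C8 next to the C7–C11 unit. This is the imprint of a germacra-1(10),4-diene whose C4=C5 epoxide has been attacked across the ten-membered ring by the C1=C10 alkene. All fifteen skeletal carbons and both oxygen-bearing positions map onto germacrone.

## Retrosynthesis

**Ester C8–O acyl bond.** Target 13 is cut at the acyl–oxygen bond, through aryl silyl ether 12, to diol 8 and the protected acid 11 (from 4-hydroxycinnamic acid 9 through the bis-silyl compound 10). Acylating last keeps the conjugated ester and the phenol away from SmI2, borohydride and alkaline peroxide. Building the cinnamate alkene on a malonate half-ester of 8 would save the protecting group but needs heat and amine base on a β-hydroxy ester. Diol 8 is nine carbons smaller and carries only two hydroxyls. The forward step must acylate the secondary C8 hydroxyl and leave the tertiary C11 hydroxyl, which hindrance should secure.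

**C8–H bond.** Diol 8 goes back to hydroxy ketone 7. A C8 ketone is preferred to any C–O bond-forming tactic at C8 because the C11 hydroxyl is 1,3 to it and can hand hydride over from the side of the C7 substituent. That gives the trans relation between the C8 oxygen and the side chain. The forward reduction must be internal delivery, not external attack.

**C7–H and C11–O bonds.** Hydroxy ketone 7 is formally an aldol of acetone. A direct aldol is rejected because an 8-ketone enolises toward the allylic C9. The C11 oxygen is therefore traced to epoxy ketone 6 and on to the isopropylidene ketone 5, with the C7 hydrogen arriving on reductive cleavage of the C7–O bond. Ketone 5 has no stereocentre in ring B. The forward steps must protonate the C7 enolate so that the side chain ends cis to C4, and must keep C1=C10 out of conjugation.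

**C4–H bond.** Ketone 5 is traced through methyl oxalate 4 to tertiary alcohol 3. The hydrogen is exchanged for a hydroxyl because a hydroxyl is what an epoxide-initiated ring closure leaves on C4. Radical replacement is chosen over dehydration and hydrogenation for three reasons:
- the hydroxyl is cis to H5;
- ionisation at C4 would run to the conjugated 4,1(10)-diene and erase C5;
- hydrogenation would have to select one of four alkenes.

The forward step must deliver the hydrogen atom anti to C6.

**C1–C5 bond (key).** Cutting the fusion bond of 3, returning hydrogen to C1 and tying the C4 oxygen back to C5, opens both rings to the ten-membered epoxide 2. Cuts inside ring B (C5–C6 with C8–C9, or C9–C10) lead to fragments from which the skeleton still has to be assembled. This cut leads to a compound that already holds every carbon, the C8 carbonyl and the C7=C11 unit. Two rings become one, and the stereochemical content shrinks to one trans epoxide. The forward reaction must bond C1 (not C10) to C5 with inversion and must lose H1 from the resulting C10 cation.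

**Epoxide C–O bonds.** Epoxide 2 comes from germacrone 1, a commercial macrocycle with no stereocentre. The forward step asks a chiral oxidant to choose one alkene of three and one enantiotopic face.

## Roads not taken

**Alternative 1: Ramberg–Bäcklund ring contraction.**
- Cut: the C1=C10 double bond itself, leading back to an eight-membered cyclic sulfone A2 in which SO2 bridges C1 and C10 and the 8,11-diol is held as an acetonide.
- Forward key step: KOH and CCl4 chlorinate one α-carbon, the α′-carbanion closes to an episulfone, and loss of SO2 gives the acetonide A1 of diol 8.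
- Merits: the alkene position is fixed by construction and no proton-loss regiochemistry arises. A1 already has all four stereocentres and is a deprotection and an acylation away from 13. In certainty of alkene placement this road is better than the chosen one.
- Weak points: A2 must first be built with C4, C5, C7 and C8 each set by separate means and with an eight-membered thiacycle closed. The extrusion has to make a tetrasubstituted alkene from two methine α-carbons, where α-chlorination is hindered and dichlorocarbene can add to the new electron-rich alkene.
- Comparison: the chosen plan answers with step economy. Both rings, C5 and the complete carbon and oxygen pattern come in two steps from a commercial compound, and the cost is the C4 deoxygenation and the C7/C8 relay.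

**Alternative 2: [4+3] cycloaddition.**
- Cut: C8–C9 and C5–C6, leading to the silyloxy diene A4 and the oxyallyl precursor A5.
- Forward key step: TMSOTf ionises A5 to a benzyloxy-substituted oxyallyl cation that adds across the diene termini of A4 to give ketone A3, with ring B closed and C1=C10 in place.
- Merits: the route is convergent, the alkene position follows from the mechanism (the central diene bond becomes C1=C10), and the C8 oxygen arrives with the cycloaddition. On these points it matches or beats the chosen plan.
- Weak points: an unsymmetrical cation meets an unsymmetrical diene, so head-to-head or head-to-tail orientation is open. C5 forms next to a quaternary C4 whose two substituents (methyl and silyloxy) differ little in size. A4 needs its own enantioselective synthesis. A3 carries a carbonyl on C7, where the target has hydrogen and the C11 carbinol, so C11 must be added to that ketone and the C7 oxygen then removed with stereocontrol next to the benzyloxy group. The C4 deoxygenation of the chosen route is needed here as well.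
- Comparison: the chosen plan sets against it a starting material whose oxidation pattern (C8 carbonyl, C7=C11) already matches.

**Alternative 3: rhodium-catalysed [5+2] cycloaddition.**
- Cut: C1–C5 and C9–C10, leading to the linalool-derived yne–vinylcyclopropane A7.
- Forward key step: [Rh(CO)2Cl]2 joins the methylalkyne and the siloxy vinylcyclopropane of A7 to give the bicyclic silyl enol ether A6, closing ring A and ring B in one catalytic event.
- Merits: the alkyne carbons become C1=C10, so the alkene position is certain. C4 comes from the chiral pool, with no asymmetric catalysis. In both respects this road is better than the chosen one, and its ring construction is as short.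
- Weak points: C5 is again set against a methyl/silyloxy quaternary centre. A6 has oxygen on C7 but none on C8, and its enol ether (C6=C7) points away from C8. The C8 oxygen, the C11 unit and removal of the C7 oxygen all remain to be done, on top of the C4 deoxygenation, and A7 itself takes several steps from linalool.
- Comparison: the chosen plan spends no step on skeleton construction beyond the key step and starts with functionality on the right carbons. It pays with reliance on proton-loss regiochemistry.

Key step: step 2

Assumption: the D-fructose-derived ketone is taken to deliver oxygen to C4=C5 of 1 with the facial sense it shows for acyclic (E)-trisubstituted alkenes, giving the (4R,5R) epoxide; if the macrocycle reverses this sense, the L-fructose-derived enantiomer of the ketone would be used.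

Assumption: epoxy ketone 6 is drawn as its (7S) epimer; either C7 epimer serves, because step 6 erases this centre.

## Route

Step 1
Reactants: 1 germacrone [(3E,7E)-3,7-dimethyl-10-(propan-2-ylidene)cyclodeca-3,7-dien-1-one]
Product: 2 (4R,5R)-germacrone 4,5-epoxide [(4R,5R)-4,5-epoxygermacra-1(10)E,7(11)-dien-8-one]
Conditions: 1,2:4,5-di-O-isopropylidene-β-D-erythro-2,3-hexodiulo-2,6-pyranose (0.3 equiv), KHSO5 (as 2KHSO5·KHSO4·K2SO4, 1.1 equiv), K2CO3, Bu4NHSO4 (cat.), MeCN/CH2(OMe)2–aq. Na2B4O7 buffer (pH 10.5), 0 °C
Reagents that add atoms: potassium peroxymonosulfate, [K+].[O-]S(=O)(=O)OO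
Why: Shi asymmetric epoxidation (chiral dioxirane, spiro transition state): the electrophilic oxidant ignores the electron-poor C7=C11 enone alkene and should prefer C4=C5 to C1=C10, which carries the inductively withdrawing CH2C(=O) group on C10. Only the outer face of each ring alkene is open and the planar-chiral conformers of 1 interconvert at 0 °C, so the catalyst selects the conformer leading to the (4R,5R) epoxide; the trans epoxide geometry follows from the E alkene.

Step 2
Reactants: 2 (4R,5R)-germacrone 4,5-epoxide
Product: 3 (4R,5R)-4-hydroxyguaia-1(10),7(11)-dien-8-one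
Conditions: p-TsOH·H2O (0.1 equiv), CH2Cl2 (dry), 0 °C → rt, short contact time, NaHCO3 quench
Reagents that add atoms: none
Why: Acid-catalysed transannular epoxide–olefin cyclisation, the reaction type by which germacrane 4,5-epoxides are converted into guai-1(10)-en-4-ols. Protonation of the epoxide oxygen in the crossed conformation of 2 places the C1=C10 π face behind the C5–O bond; C1 attacks C5 with inversion while the C4–O bond stays intact, so C4 keeps its configuration and the new C5 centre is fixed by the (5R) epoxide carbon alone (H5 ends cis to the C4 hydroxyl, C6 cis to C15). Ring A closes through the new C1–C5 bond in a five-membered closure that is endo with respect to the epoxide (C4 and C5 both in the ring) and exo with respect to the alkene (C10 outside); ring B is the remaining seven-membered loop, for which the same bond is endo to the alkene and exo to the breaking C5–O bond. Regiochemistry at the alkene is Markovnikov: bonding at C1 leaves the charge on tertiary C10, whereas C10–C5 bonding would put it on secondary C1 and C1–C4 bonding would need a four-membered ring. The C10 cation then loses H1 to give the tetrasubstituted C1=C10 alkene, the most substituted of the three alkenes open to it; an exocyclic 10(14) isomer, if formed, can re-enter the cation by reprotonation under the same acid. The step needs a non-nucleophilic medium so that C10 is not trapped, and a short contact time so that the tertiary C4 alcohol is not ionised.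

Step 3
Reactants: 3 (4R,5R)-4-hydroxyguaia-1(10),7(11)-dien-8-one
Product: 4 (4R,5R)-8-oxoguaia-1(10),7(11)-dien-4-yl methyl oxalate
Conditions: ClC(O)CO2Me (2 equiv), Et3N, DMAP (0.2 equiv), CH2Cl2, 0 °C → rt
Reagents that add atoms: methyl chlorooxoacetate, COC(=O)C(=O)Cl
Why: Acylation of the tertiary alcohol by the highly electrophilic oxalyl half-ester chloride under DMAP catalysis; no stereocentre is touched and the amine base is too weak to enolise the ketone toward C9.

Step 4
Reactants: 4 (4R,5R)-8-oxoguaia-1(10),7(11)-dien-4-yl methyl oxalate
Product: 5 (4S,5S)-guaia-1(10),7(11)-dien-8-one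
Conditions: Bu3SnH (2 equiv), AIBN (0.2 equiv), toluene, 110 °C
Reagents that add atoms: none
Why: Tin hydride deoxygenation of a tertiary alkyl methyl oxalate (a Barton–McCombie-type radical chain): Bu3Sn• adds to the oxalate carbonyl and β-scission releases the tertiary C4 radical. Bu3SnH should deliver hydrogen to the face of the ring A radical anti to the C5–C6 bond (the face of H5), which leaves C15 cis to C6 and sets C4 as S under kinetic control; the tetrasubstituted alkenes and the hindered enone are poor partners for stannyl radicals.

Step 5
Reactants: 5 (4S,5S)-guaia-1(10),7(11)-dien-8-one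
Product: 6 (4S,5S,7S)-7,11-epoxyguai-1(10)-en-8-one
Conditions: 30% aq. H2O2, LiOH (0.3 equiv), MeOH, 0 °C
Reagents that add atoms: hydrogen peroxide, OO
Why: Weitz–Scheffer nucleophilic epoxidation, as used on α-isopropylidene cycloalkanones: hydroperoxide adds to C11 and the enolate closes on oxygen. The electron-rich C1=C10 alkene is inert to a nucleophilic oxidant, and sub-stoichiometric hydroxide at 0 °C limits enolisation toward C9; the C7 configuration is erased in step 6.

Step 6
Reactants: 6 (4S,5S,7S)-7,11-epoxyguai-1(10)-en-8-one
Product: 7 (4S,5S,7R)-11-hydroxyguai-1(10)-en-8-one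
Conditions: SmI2 (2.5 equiv), THF/MeOH (2:1), −90 °C; pH 7 phosphate buffer
Reagents that add atoms: none
Why: SmI2 reduction of an α,β-epoxy ketone to the β-hydroxy ketone: two electron transfers cleave the C7–O bond and leave the C11 alkoxide and a samarium enolate that MeOH protonates at C7. Protonation along the pseudo-axial direction of ring B puts the bulky C(CH3)2OH group pseudo-equatorial and cis to C4 across the ring (H7 cis to H5; the descriptor is 7R only because the C8 carbonyl outranks C11), which should also be the more stable C7 epimer; −90 °C and a neutral quench suppress retro-aldol loss of acetone.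

Step 7
Reactants: 7 (4S,5S,7R)-11-hydroxyguai-1(10)-en-8-one
Product: 8 (4S,5S,7S,8S)-guai-1(10)-ene-8,11-diol
Conditions: Me4NBH(OAc)3 (5 equiv), MeCN/AcOH (1:1), −30 → 0 °C
Reagents that add atoms: none
Why: Evans–Saksena hydroxyl-directed reduction: the C11 hydroxyl exchanges for acetate on boron and hydride is delivered intramolecularly to C8 from the side of the C7 substituent. H8 therefore ends cis to the side chain and the C8 hydroxyl trans to it (8S); the reagent does not reduce a ketone that lacks a bound hydroxyl, and the acidic medium cannot trigger retro-aldol cleavage.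

Step 8
Reactants: 9 4-hydroxycinnamic acid [(E)-3-(4-hydroxyphenyl)prop-2-enoic acid]
Product: 11 (E)-4-(tert-butyldimethylsilyloxy)cinnamic acid, via bis-silylated 4-hydroxycinnamic acid 10 (not isolated)
Conditions: TBSCl (2.3 equiv), imidazole, DMF, rt; then AcOH/THF/H2O, rt
Reagents that add atoms: tert-butyldimethylsilyl chloride, CC(C)(C)[Si](C)(C)Cl
Why: Silylation of both acidic hydroxyls, then selective hydrolysis of the labile silyl ester in aqueous acetic acid; the aryl silyl ether is stable to these conditions and the E alkene is untouched.

Step 9
Reactants: 8 (4S,5S,7S,8S)-guai-1(10)-ene-8,11-diol; 11 (E)-4-(tert-butyldimethylsilyloxy)cinnamic acid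
Product: 12 (4S,5S,7S,8S)-11-hydroxyguai-1(10)-en-8-yl (E)-4-(tert-butyldimethylsilyloxy)cinnamate
Conditions: DCC (1.3 equiv), DMAP (0.3 equiv), CH2Cl2, 0 °C → rt
Reagents that add atoms: none
Why: Steglich esterification: the DMAP-activated acyl group is taken up by the secondary C8 hydroxyl, the tertiary C11 hydroxyl being too hindered to compete; no stereocentre is affected and the E geometry of the acid is retained.

Step 10
Reactants: 12 (4S,5S,7S,8S)-11-hydroxyguai-1(10)-en-8-yl (E)-4-(tert-butyldimethylsilyloxy)cinnamate
Product: 13 (4S,5S,7S,8S)-11-hydroxyguai-1(10)-en-8-yl (E)-4-hydroxycinnamate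
Conditions: TBAF (1.1 equiv), AcOH (1.1 equiv), THF, 0 °C
Reagents that add atoms: none
Why: Fluoride cleavage of the aryl silyl ether; acetic acid buffers the phenoxide so that neither ester cleavage nor acyl transfer to the C11 hydroxyl should occur.

## Compound list

1 | germacrone, (3E,7E)-3,7-dimethyl-10-(propan-2-ylidene)cyclodeca-3,7-dien-1-one | C/C1=C\CC/C(C)=C/CC(=C(C)C)C(=O)C1 | starting material
2 | (4R,5R)-germacrone 4,5-epoxide, (4R,5R)-4,5-epoxygermacra-1(10)E,7(11)-dien-8-one | C/C1=C\CC[C@@]2(C)O[C@@H]2CC(=C(C)C)C(=O)C1 | intermediate
3 | (4R,5R)-4-hydroxyguaia-1(10),7(11)-dien-8-one (C4 hydroxyl cis to H5) | CC1=C2CC[C@@](C)(O)[C@@H]2CC(=C(C)C)C(=O)C1 | intermediate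
4 | (4R,5R)-8-oxoguaia-1(10),7(11)-dien-4-yl methyl oxalate | CC1=C2CC[C@@](C)(OC(=O)C(=O)OC)[C@@H]2CC(=C(C)C)C(=O)C1 | intermediate
5 | (4S,5S)-guaia-1(10),7(11)-dien-8-one (H4 cis to H5) | CC1=C2CC[C@H](C)[C@@H]2CC(=C(C)C)C(=O)C1 | intermediate
6 | (4S,5S,7S)-7,11-epoxyguai-1(10)-en-8-one (epoxide oxygen on the face of H5) | CC1=C2CC[C@H](C)[C@@H]2C[C@@]3(OC3(C)C)C(=O)C1 | intermediate
7 | (4S,5S,7R)-11-hydroxyguai-1(10)-en-8-one (H7 cis to H5) | CC1=C2CC[C@H](C)[C@@H]2C[C@H](C(C)(C)O)C(=O)C1 | intermediate
8 | (4S,5S,7S,8S)-guai-1(10)-ene-8,11-diol (C8 hydroxyl trans to the C7 side chain) | CC1=C2CC[C@H](C)[C@@H]2C[C@H](C(C)(C)O)[C@@H](O)C1 | intermediate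
9 | 4-hydroxycinnamic acid, (E)-3-(4-hydroxyphenyl)prop-2-enoic acid | OC(=O)/C=C/c1ccc(O)cc1 | starting material
10 | tert-butyldimethylsilyl (E)-4-(tert-butyldimethylsilyloxy)cinnamate | CC(C)(C)[Si](C)(C)OC(=O)/C=C/c1ccc(O[Si](C)(C)C(C)(C)C)cc1 | intermediate (not isolated)
11 | (E)-4-(tert-butyldimethylsilyloxy)cinnamic acid | OC(=O)/C=C/c1ccc(O[Si](C)(C)C(C)(C)C)cc1 | intermediate
12 | (4S,5S,7S,8S)-11-hydroxyguai-1(10)-en-8-yl (E)-4-(tert-butyldimethylsilyloxy)cinnamate | CC1=C2CC[C@H](C)[C@@H]2C[C@H](C(C)(C)O)[C@@H](OC(=O)/C=C/c2ccc(O[Si](C)(C)C(C)(C)C)cc2)C1 | intermediate
13 | (4S,5S,7S,8S)-11-hydroxyguai-1(10)-en-8-yl (E)-4-hydroxycinnamate | CC1=C2CC[C@H](C)[C@@H]2C[C@H](C(C)(C)O)[C@@H](OC(=O)/C=C/c2ccc(O)cc2)C1 | target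

## Step count and least certain steps

Total: 10 steps. Longest linear sequence: 9 steps (1 to 13 through steps 1–7, 9 and 10); step 8 is a one-step branch.

**Step 2 (key step).** The most likely failure is proton loss from the C10 cation in the wrong direction. Loss toward C9 gives the cross-conjugated 7(11),9-dienone, helped by the acidity the C8 carbonyl confers on H9. Loss toward C14 gives the exocyclic alkene. Trapping of the cation by adventitious water and opening of the epoxide at tertiary C4 are lesser risks.

The fallback removes the carbonyl before the cyclisation, so that C9 is an ordinary methylene. It sets out from 2. NaBH4/CeCl3·7H2O in MeOH at −40 °C should reduce the ketone to (4R,5R,8S)-4,5-epoxygermacra-1(10),7(11)-dien-8-ol F1 (drawn as one C8 epimer; either serves). The free alcohol would attack C5, so Ac2O/pyridine converts it into (4R,5R,8S)-4,5-epoxygermacra-1(10),7(11)-dien-8-yl acetate F2. The same p-TsOH cyclisation should then give (4R,5R,8S)-4-hydroxyguaia-1(10),7(11)-dien-8-yl acetate F3. K2CO3 in MeOH frees (4R,5R,8S)-guaia-1(10),7(11)-diene-4,8-diol F4, and Dess–Martin periodinane oxidises only the secondary allylic hydroxyl, coming back to the route at 3.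

**Step 5.** Hydroxide may enolise the ketone toward C9 and move C1=C10 into conjugation, where the new, less hindered enone would be epoxidised instead. Attack at the fully substituted C11 may also be slow.

The fallback replaces nucleophilic epoxidation of the ketone by hydroxyl-directed electrophilic epoxidation at the alcohol level. From 5, NaBH4/CeCl3·7H2O gives (4S,5S,8S)-guaia-1(10),7(11)-dien-8-ol F5 (either C8 epimer serves). VO(acac)2 with t-BuOOH epoxidises the allylic alkene syn to the hydroxyl much faster than the homoallylic C1=C10, giving (4S,5S,7R,8S)-7,11-epoxyguai-1(10)-en-8-ol F6. Dess–Martin periodinane then returns the ketone, rejoining the route at 6.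

**Step 4.** Hydrogen-atom transfer to the planar C4 radical may show poor facial selectivity, and the tertiary oxalate may undergo thermal elimination at 110 °C.

The fallback sets C4 by catalytic hydrogenation and starts from 3. SOCl2/pyridine at 0 °C eliminates in an anti sense; H5 is syn to the leaving group and cannot be lost, so C5 is safe. This should give (5S)-guaia-1(10),3,7(11)-trien-8-one F7 with some (5S)-guaia-1(10),4(15),7(11)-trien-8-one F8. Hydrogenation of the mixture with RhCl(PPh3)3 and H2 in benzene/EtOH should add hydrogen anti to C6 and leave the two tetrasubstituted alkenes alone. Both isomers converge on 5.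

**Step 6.** The samarium enolate may be protonated from the wrong face of C7, and the β-alkoxy ketone may undergo retro-aldol cleavage with loss of acetone.

The fallback avoids both the enolate and the β-hydroxy ketone. From 6, a Wharton transposition (N2H4·H2O, AcOH cat., MeOH) should give (4S,5S)-guaia-1(10),7-dien-11-ol F9. Hydroboration–oxidation of its trisubstituted C7=C8 alkene (BH3·THF, 0 °C; then NaOH/H2O2) adds H to C7 and OH to C8 on the same face. This fixes the trans relation of the C8 oxygen and the side chain by mechanism. The route is rejoined at 8, and step 7 is bypassed.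

**Step 1.** Enantioselection may be incomplete on a conformationally mobile macrocycle, some 1,10-epoxide or bis-epoxide may form, and the β,γ-unsaturated ketone may isomerise at pH 10.5.

The fallback exchanges asymmetric catalysis for resolution. From 1, buffered mCPBA in CH2Cl2 at 0 °C gives the racemic 4,5-epoxide, that is 2 together with (4S,5S)-germacrone 4,5-epoxide F10. Preparative chromatography on a chiral stationary phase separates the two and returns to the route at 2.

## Further compounds

F1 | step 2 | (4R,5R,8S)-4,5-epoxygermacra-1(10),7(11)-dien-8-ol | C/C1=C\CC[C@@]2(C)O[C@@H]2CC(=C(C)C)[C@@H](O)C1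
F2 | step 2 | (4R,5R,8S)-4,5-epoxygermacra-1(10),7(11)-dien-8-yl acetate | C/C1=C\CC[C@@]2(C)O[C@@H]2CC(=C(C)C)[C@@H](OC(C)=O)C1
F3 | step 2 | (4R,5R,8S)-4-hydroxyguaia-1(10),7(11)-dien-8-yl acetate | CC1=C2CC[C@@](C)(O)[C@@H]2CC(=C(C)C)[C@@H](OC(C)=O)C1
F4 | step 2 | (4R,5R,8S)-guaia-1(10),7(11)-diene-4,8-diol | CC1=C2CC[C@@](C)(O)[C@@H]2CC(=C(C)C)[C@@H](O)C1
F5 | step 5 | (4S,5S,8S)-guaia-1(10),7(11)-dien-8-ol | CC1=C2CC[C@H](C)[C@@H]2CC(=C(C)C)[C@@H](O)C1
F6 | step 5 | (4S,5S,7R,8S)-7,11-epoxyguai-1(10)-en-8-ol | CC1=C2CC[C@H](C)[C@@H]2C[C@@]3(OC3(C)C)[C@@H](O)C1
F7 | step 4 | (5S)-guaia-1(10),3,7(11)-trien-8-one | CC1=C2CC=C(C)[C@@H]2CC(=C(C)C)C(=O)C1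
F8 | step 4 | (5S)-guaia-1(10),4(15),7(11)-trien-8-one | CC1=C2CCC(=C)[C@@H]2CC(=C(C)C)C(=O)C1
F9 | step 6 | (4S,5S)-guaia-1(10),7-dien-11-ol | CC1=C2CC[C@H](C)[C@@H]2CC(C(C)(C)O)=CC1
F10 | step 1 | (4S,5S)-germacrone 4,5-epoxide | C/C1=C\CC[C@]2(C)O[C@H]2CC(=C(C)C)C(=O)C1
A1 | alternative 1 | acetonide of (4S,5S,7S,8S)-guai-1(10)-ene-8,11-diol | CC1=C2CC[C@H](C)[C@@H]2C[C@H]2[C@@H](OC(C)(C)OC2(C)C)C1
A2 | alternative 1 | eight-membered cyclic sulfone with SO2 between C1 and C10 and the 8,11-acetonide (C1 and C10 configurations undefined) | C[C@H]1CCC2[C@H]1C[C@H]1[C@@H](OC(C)(C)OC1(C)C)CC(C)S2(=O)=O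
A3 | alternative 2 | 8-benzyloxy-4-(triethylsilyloxy)guai-1(10)-en-7-one | CC1=C2CC[C@@](C)(O[Si](CC)(CC)CC)[C@@H]2CC(=O)[C@@H](OCc3ccccc3)C1
A4 | alternative 2 | (R)-1-methyl-3-(prop-1-en-2-yl)cyclopent-2-en-1-yl triethylsilyl ether | C=C(C)C1=C[C@](C)(O[Si](CC)(CC)CC)CC1
A5 | alternative 2 | 3,3-bis(benzyloxy)-2-(trimethylsilyloxy)prop-1-ene | C=C(O[Si](C)(C)C)C(OCc1ccccc1)OCc1ccccc1
A6 | alternative 3 | 4-(triethylsilyloxy)guaia-1(10),6-dien-7-yl tert-butyldimethylsilyl ether | CC1=C2CC[C@@](C)(O[Si](CC)(CC)CC)[C@@H]2C=C(O[Si](C)(C)C(C)(C)C)CC1
A7 | alternative 3 | (R,E)-1-[1-(tert-butyldimethylsilyloxy)cyclopropyl]-3-methyl-3-(triethylsilyloxy)oct-1-en-6-yne | CC#CCC[C@@](C)(O[Si](CC)(CC)CC)/C=C/C1(O[Si](C)(C)C(C)(C)C)CC1
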